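**Retrosynthetic overview**
1. The target is two identical 7-acetyl-3,6,8-trihydroxy-4,4-dimethylnaphthalen-1(4H)-one halves joined C2–CH2–C2'. The bridging carbon is removed as formaldehyde (Knoevenagel–Michael at C2).
2. Ring B is opened at C1–C2: Dieckmann condensation of the side-chain methyl ketone (C2/C3) onto the C1 methyl ester. The C7 acetyl is placed before this closure, at the resorcylate stage, because afterwards the enolised 1,3-dione carbon C2 would compete for the acylating agent.
3. The strategy rests on ring A being a β-resorcylate: the C1 carboxyl carbon sits on C8a, hydroxyls on C8 and C6, and the quaternary C4 on C4a. The C4a–C8a bond is therefore the aldol bond of a 3,5,7-triketo ester, released from a diketo-dioxinone by thermolysis in methanol, with the C3 ketone masked as a dioxolane.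
4. The diketo-dioxinone comes from the dianion of the keto-dioxinone and the acyl imidazole of ketalised 2,2-dimethylacetoacetic acid.
5. Ring order: ring A (step 6), ring B (step 8), then dimerisation (step 9).

Key step: step 6

Assumption: the target is taken as the drawn enol tautomer of a freely tautomerising bis(cyclic 1,3-dione); it has no stereocentre, and ring atoms are numbered as in naphthalen-1(4H)-one.

**Step 1**
Reactants: 1 2,2,6-trimethyl-4H-1,3-dioxin-4-one
Product: 2 2,2-dimethyl-6-(2-oxopropyl)-4H-1,3-dioxin-4-one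
Conditions: 1 (2 equiv), LiN(SiMe3)2 (2 equiv), THF, −78 °C; AcCl (1 equiv), −78 °C; aq. NH4Cl
Reagents that add atoms: acetyl chloride, CC(=O)Cl
Why: γ-Deprotonation of the vinylogous ester gives the lithium dienolate, which should be C-acylated at the γ-carbon by acetyl chloride (vinylogous Claisen acylation), the second equivalent of dienolate taking up the proton of the more acidic product.

**Step 2**
Reactants: 3 methyl 2,2-dimethyl-3-oxobutanoate; 4 ethylene glycol
Product: 5 methyl 2-methyl-2-(2-methyl-1,3-dioxolan-2-yl)propanoate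
Conditions: 4 (3 equiv), p-TsOH·H2O (cat.), PhMe, reflux, Dean–Stark
Reagents that add atoms: none
Why: Acid-catalysed ketalisation with azeotropic removal of water should convert only the ketone, since the neopentyl-type ester resists transesterification.

**Step 3**
Reactants: 5 methyl 2-methyl-2-(2-methyl-1,3-dioxolan-2-yl)propanoate
Product: 6 2-methyl-2-(2-methyl-1,3-dioxolan-2-yl)propanoic acid
Conditions: NaOH (5 equiv), MeOH–H2O, 70 °C; cold 1 M HCl to pH 4, 0 °C, EtOAc extraction
Reagents that add atoms: sodium hydroxide, [Na+].[OH-]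
Why: Saponification of the hindered ester needs heat, which the base-stable dioxolane tolerates, and brief cold acidification to pH 4 should free the acid without ketal cleavage.

**Step 4**
Reactants: 6 2-methyl-2-(2-methyl-1,3-dioxolan-2-yl)propanoic acid
Product: 7 1-(1H-imidazol-1-yl)-2-methyl-2-(2-methyl-1,3-dioxolan-2-yl)propan-1-one
Conditions: 1,1'-carbonyldiimidazole (1.1 equiv), THF, 25 to 40 °C; used crude
Reagents that add atoms: 1,1'-carbonyldiimidazole, O=C(n1ccnc1)n1ccnc1
Why: Carbonyldiimidazole activation gives the acyl imidazole under neutral conditions that spare the dioxolane, and the quaternary α-carbon excludes ketene formation.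

**Step 5**
Reactants: 2 2,2-dimethyl-6-(2-oxopropyl)-4H-1,3-dioxin-4-one; 7 1-(1H-imidazol-1-yl)-2-methyl-2-(2-methyl-1,3-dioxolan-2-yl)propan-1-one
Product: 8 2,2-dimethyl-6-[5-methyl-5-(2-methyl-1,3-dioxolan-2-yl)-2,4-dioxohexyl]-4H-1,3-dioxin-4-one
Conditions: 2 (2.2 equiv), LiN(iPr)2 (4.4 equiv), THF, −78 °C; 7 (1 equiv), −78 to −20 °C; AcOH, then pH 7 phosphate buffer
Reagents that add atoms: none
Why: The dianion of the keto-dioxinone should react at its terminal, more basic carbon with the non-enolisable acyl imidazole in a Claisen-type C-acylation, the excess dianion absorbing the proton of the acidic triketone product.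

**Step 6**
Reactants: 8 2,2-dimethyl-6-[5-methyl-5-(2-methyl-1,3-dioxolan-2-yl)-2,4-dioxohexyl]-4H-1,3-dioxin-4-one; 9 methanol
Product: 13 methyl 2,4-dihydroxy-6-(2-methyl-3-oxobutan-2-yl)benzoate, via acylketene 10 (not isolated), via triketo ester 11 (not isolated), via ketal resorcylate 12 (not isolated)
Conditions: MeOH (10 equiv), PhMe, 110 °C, sealed tube; concentrate; Cs2CO3 (2 equiv), MeOH, 25 °C; then 3 M aq. HCl, THF–MeOH, 25 to 40 °C
Reagents that add atoms: water, O
Why: At 110 °C the dioxinone undergoes a retro-[4+2] loss of acetone to the acylketene 10, which methanol captures as the β-keto ester 11, so the ketene carbon becomes C1 at the ester oxidation level. Cs2CO3 then deprotonates the C8a methylene, the most acidic one because it lies between the ester and the C8 ketone, and this carbon adds to the C4a ketone in a 6-(enolexo)-exo-trig aldol closure that forms the C4a–C8a bond and ring A. Loss of one molecule of water from the aldol adduct and enolisation of the C8 and C6 carbonyl groups give the aromatic ring 12 with both hydroxyls free, and the aqueous HCl that completes the dehydration also hydrolyses the dioxolane to the C3 methyl ketone. The closest known reaction type is the ketene trapping and aldol aromatisation of diketo-dioxinones to β-resorcylates. No stereocentre is formed. The step needs the C8a-to-C4a aldol to win over Claisen closure of C5 onto C1 and over aldol attack of C7 on C3, which the poorly electrophilic ester at C1, the quaternary C4 (C4a can enolise only towards C5) and the dioxolane at C3 secure.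

**Step 7**
Reactants: 13 methyl 2,4-dihydroxy-6-(2-methyl-3-oxobutan-2-yl)benzoate
Product: 14 methyl 3-acetyl-2,4-dihydroxy-6-(2-methyl-3-oxobutan-2-yl)benzoate
Conditions: AcCl (1.5 equiv), TiCl4 (3 equiv), CH2Cl2, 0 °C to reflux; 1 M aq. HCl
Reagents that add atoms: acetyl chloride, CC(=O)Cl
Why: TiCl4-mediated Friedel–Crafts ortho-acylation of the phenol (with in situ Fries shift of any aryl acetate) should go to C3, the only position ortho to both hydroxyls, because C5 is shielded by the adjacent quaternary carbon and no enolised 1,3-dione is yet present to compete.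

**Step 8**
Reactants: 14 methyl 3-acetyl-2,4-dihydroxy-6-(2-methyl-3-oxobutan-2-yl)benzoate
Product: 15 7-acetyl-3,6,8-trihydroxy-4,4-dimethylnaphthalen-1(4H)-one
Conditions: KOtBu (5 equiv), THF, 0 to 60 °C; 1 M aq. HCl
Reagents that add atoms: none
Why: Dieckmann condensation: the side-chain ketone can enolise only towards its methyl group, whose enolate closes ring B by 6-exo-trig attack on the ester (C1–C2 bond), while the aryl acetyl enolate cannot reach the ester and deprotonation of the product 1,3-dione drives the equilibrium.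

**Step 9**
Reactants: 15 7-acetyl-3,6,8-trihydroxy-4,4-dimethylnaphthalen-1(4H)-one (two molecules)
Product: 17 2,2'-methanediylbis[7-acetyl-3,6,8-trihydroxy-4,4-dimethylnaphthalen-1(4H)-one], via 2-methylidene trione 16 (not isolated)
Conditions: 37% aq. CH2O (0.5 equiv), NaOAc (cat.), EtOH–H2O, 25 °C
Reagents that add atoms: formaldehyde, C=O
Why: Knoevenagel condensation of formaldehyde at C2 of the cyclic 1,3-dione gives the methylidene trione 16, which a second molecule of 15 should trap by Michael addition as in the formation of methylenebis(dimedone), the hindered and doubly acyl-deactivated C5 staying untouched.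

**Compound list**
1 | 2,2,6-trimethyl-4H-1,3-dioxin-4-one | CC1=CC(=O)OC(C)(C)O1 | starting material
2 | 2,2-dimethyl-6-(2-oxopropyl)-4H-1,3-dioxin-4-one | CC(=O)CC1=CC(=O)OC(C)(C)O1 | intermediate
3 | methyl 2,2-dimethyl-3-oxobutanoate | COC(=O)C(C)(C)C(C)=O | starting material
4 | ethylene glycol | OCCO | starting material
5 | methyl 2-methyl-2-(2-methyl-1,3-dioxolan-2-yl)propanoate | COC(=O)C(C)(C)C1(C)OCCO1 | intermediate
6 | 2-methyl-2-(2-methyl-1,3-dioxolan-2-yl)propanoic acid | OC(=O)C(C)(C)C1(C)OCCO1 | intermediate
7 | 1-(1H-imidazol-1-yl)-2-methyl-2-(2-methyl-1,3-dioxolan-2-yl)propan-1-one | O=C(n1ccnc1)C(C)(C)C1(C)OCCO1 | intermediate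
8 | 2,2-dimethyl-6-[5-methyl-5-(2-methyl-1,3-dioxolan-2-yl)-2,4-dioxohexyl]-4H-1,3-dioxin-4-one | CC1(C)OC(=O)C=C(CC(=O)CC(=O)C(C)(C)C2(C)OCCO2)O1 | intermediate
9 | methanol | CO | starting material
10 | 8-methyl-8-(2-methyl-1,3-dioxolan-2-yl)non-1-ene-1,3,5,7-tetrone (acylketene) | O=C=CC(=O)CC(=O)CC(=O)C(C)(C)C1(C)OCCO1 | intermediate
11 | methyl 8-methyl-8-(2-methyl-1,3-dioxolan-2-yl)-3,5,7-trioxononanoate | COC(=O)CC(=O)CC(=O)CC(=O)C(C)(C)C1(C)OCCO1 | intermediate
12 | methyl 2,4-dihydroxy-6-[2-(2-methyl-1,3-dioxolan-2-yl)propan-2-yl]benzoate | COC(=O)c1c(O)cc(O)cc1C(C)(C)C1(C)OCCO1 | intermediate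
13 | methyl 2,4-dihydroxy-6-(2-methyl-3-oxobutan-2-yl)benzoate | COC(=O)c1c(O)cc(O)cc1C(C)(C)C(C)=O | intermediate
14 | methyl 3-acetyl-2,4-dihydroxy-6-(2-methyl-3-oxobutan-2-yl)benzoate | COC(=O)c1c(O)c(C(C)=O)c(O)cc1C(C)(C)C(C)=O | intermediate
15 | 7-acetyl-3,6,8-trihydroxy-4,4-dimethylnaphthalen-1(4H)-one | CC(=O)c1c(O)cc2c(c1O)C(=O)C=C(O)C2(C)C | intermediate
16 | 7-acetyl-6,8-dihydroxy-4,4-dimethyl-2-methylidenenaphthalene-1,3(2H,4H)-dione | CC(=O)c1c(O)cc2c(c1O)C(=O)C(=C)C(=O)C2(C)C | intermediate
17 | 2,2'-methanediylbis[7-acetyl-3,6,8-trihydroxy-4,4-dimethylnaphthalen-1(4H)-one] (CNP0295164.0) | CC(=O)c1c(O)cc2c(c1O)C(=O)C(CC1=C(O)C(C)(C)c3cc(O)c(C(C)=O)c(O)c3C1=O)=C(O)C2(C)C | target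

**Total step count:** 9
**Longest linear sequence:** 8 steps (steps 2, 3, 4, 5, 6, 7, 8 and 9, from 3)

**Steps most likely to fail**

Step 6. The aldol closure onto the C4a ketone, which sits next to a quaternary carbon carrying the dioxolane, may be slower than closure of the open-chain triketo ester through oxygen to a pyranone or through Claisen attack on the ester. Fallback, setting out from 8 and returning at 13: the open-chain ester is avoided by aromatising with the dioxinone ring intact. Treatment of 8 with Et3N in CH2Cl2 at 25 °C should give, by aldol attack of the dioxinone α-carbon on the same ketone and dehydration, 7-hydroxy-2,2-dimethyl-5-[2-(2-methyl-1,3-dioxolan-2-yl)propan-2-yl]-4H-1,3-benzodioxin-4-one F1. In this substrate the lactone carbonyl is locked in the ring and cannot enter a Claisen or pyranone closure. Opening of F1 with NaOMe in MeOH at reflux should give the methyl ester 12, and aqueous HCl in THF then frees the ketone to give 13.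

Step 8. Deprotonation of both phenols may leave the doubly ortho-substituted ester too electron-rich for the enolate to add, so that the cyclisation stalls or intermolecular condensation takes over. Fallback, setting out from 14 and returning at 15: the phenols are masked before the ring closure. Benzylation of 14 (BnBr, Cs2CO3, DMF, 60 °C) should give methyl 3-acetyl-2,4-bis(benzyloxy)-6-(2-methyl-3-oxobutan-2-yl)benzoate F2. Dieckmann condensation of F2 with LiN(SiMe3)2 in THF should give 7-acetyl-6,8-bis(benzyloxy)-3-hydroxy-4,4-dimethylnaphthalen-1(4H)-one F3. Hydrogenolysis (H2, Pd/C, EtOAc) then gives 15.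

Step 5. The neopentyl-type acyl imidazole may react too slowly with the dianion, which would then act as a base or decompose on warming. Fallback, setting out from 5 and returning at 8: the carbon–carbon bond is made by aldol addition to an aldehyde and the oxidation level is corrected afterwards. Reduction of 5 with LiAlH4 in THF should give 2-methyl-2-(2-methyl-1,3-dioxolan-2-yl)propan-1-ol F4. Swern oxidation ((COCl)2, DMSO, Et3N, −78 °C) gives the non-enolisable 2-methyl-2-(2-methyl-1,3-dioxolan-2-yl)propanal F5. Addition of the dianion of 2 (LiN(iPr)2, THF, −78 °C) to F5 should give racemic 6-[4-hydroxy-5-methyl-5-(2-methyl-1,3-dioxolan-2-yl)-2-oxohexyl]-2,2-dimethyl-4H-1,3-dioxin-4-one F6. Oxidation of F6 with Dess–Martin periodinane (NaHCO3, CH2Cl2) gives 8.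

**Further compounds**
F1 | step 6 | 7-hydroxy-2,2-dimethyl-5-[2-(2-methyl-1,3-dioxolan-2-yl)propan-2-yl]-4H-1,3-benzodioxin-4-one | CC1(C)OC(=O)c2c(O1)cc(O)cc2C(C)(C)C1(C)OCCO1
F2 | step 8 | methyl 3-acetyl-2,4-bis(benzyloxy)-6-(2-methyl-3-oxobutan-2-yl)benzoate | COC(=O)c1c(OCc2ccccc2)c(C(C)=O)c(OCc2ccccc2)cc1C(C)(C)C(C)=O
F3 | step 8 | 7-acetyl-6,8-bis(benzyloxy)-3-hydroxy-4,4-dimethylnaphthalen-1(4H)-one | CC(=O)c1c(OCc2ccccc2)cc2c(c1OCc1ccccc1)C(=O)C=C(O)C2(C)C
F4 | step 5 | 2-methyl-2-(2-methyl-1,3-dioxolan-2-yl)propan-1-ol | OCC(C)(C)C1(C)OCCO1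
F5 | step 5 | 2-methyl-2-(2-methyl-1,3-dioxolan-2-yl)propanal | O=CC(C)(C)C1(C)OCCO1
F6 | step 5 | 6-[4-hydroxy-5-methyl-5-(2-methyl-1,3-dioxolan-2-yl)-2-oxohexyl]-2,2-dimethyl-4H-1,3-dioxin-4-one (racemic) | CC1(C)OC(=O)C=C(CC(=O)CC(O)C(C)(C)C2(C)OCCO2)O1
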